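## Retrosynthetic overview

1. The C1=C10 enone olefin is cut last: ring-closing metathesis of an acyclic bis-epoxy dienone diacetate, so the ten-membered carbocycle is the final ring formed.
2. The isopropenyl ketone comes from a PMB-masked C9 carbinol, and the two acetates from a diol.
3. Both oxiranes come from primary allylic alcohols by two sequential Sharpless epoxidations: C7/C11 first (L-tartrate), C4/C5 second (D-tartrate, after unmasking C15-OH).
4. The skipped diene is cut at C6–C7: copper-catalysed anti-methylmagnesiation of an alkynol (fragment B), trapped with an allylic bromide (fragment A), fixes the tetrasubstituted alkene geometry.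
5. Fragment A comes from but-2-yne-1,4-diol (hydroalumination–iodination, Negishi); fragment B from methacrolein and propargyl bromide. Ring order: C7/C11 oxirane, C4/C5 oxirane, carbocycle.

Assumptions: atom labels C1–C15 follow germacrane numbering of the target (C9 = ketone carbon, C12 and C15 = acetoxymethyl carbons). The C9 carbinol, made racemic in step 5, is carried as a 1:1 epimer mixture (left unspecified in the SMILES) until step 14 removes it.

## Route

Step 1
Reactants: 1 but-2-yne-1,4-diol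
Product: 2 4-[(tert-butyldimethylsilyl)oxy]but-2-yn-1-ol
Conditions: NaH (1 equiv), THF, 0 °C; TBSCl (1 equiv), rt
Reagents that add atoms: tert-butyldimethylsilyl chloride, CC(C)(C)[Si](C)(C)Cl
Why: Monosilylation of a symmetrical diol through its poorly soluble monosodium alkoxide (O-silylation) gives the mono-ether selectively and differentiates the future C6 and C15 oxygens.

Step 2
Reactants: 2 4-[(tert-butyldimethylsilyl)oxy]but-2-yn-1-ol
Product: 4 (2Z)-4-[(tert-butyldimethylsilyl)oxy]-3-iodobut-2-en-1-ol, via cyclic vinylalanate 3 (not isolated)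
Conditions: NaAlH2(OCH2CH2OMe)2, THF, 0 °C; then I2, −78 → 0 °C
Reagents that add atoms: iodine, II
Why: Hydroxyl-directed trans-hydroalumination puts aluminium on the distal alkyne carbon inside a five-membered chelate, and iodinolysis with retention gives the (Z)-vinyl iodide (hydroalumination–iodination).

Step 3
Reactants: 4 (2Z)-4-[(tert-butyldimethylsilyl)oxy]-3-iodobut-2-en-1-ol; 5 but-3-en-1-ylzinc bromide
Product: 6 (2E)-3-{[(tert-butyldimethylsilyl)oxy]methyl}hepta-2,6-dien-1-ol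
Conditions: PdCl2(dppf) (5 mol %), THF, rt → 45 °C
Reagents that add atoms: none
Why: Negishi cross-coupling replaces iodide with retention of alkene geometry, so the butenyl chain (C3) ends up cis to the CH2OH arm (C6), the relationship that later becomes the cis-oxirane.

Step 4
Reactants: 6 (2E)-3-{[(tert-butyldimethylsilyl)oxy]methyl}hepta-2,6-dien-1-ol
Product: 7 (2E)-1-bromo-3-{[(tert-butyldimethylsilyl)oxy]methyl}hepta-2,6-diene
Conditions: CBr4, PPh3, CH2Cl2, 0 °C
Reagents that add atoms: carbon tetrabromide, BrC(Br)(Br)Br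
Why: Appel bromination converts the primary allylic alcohol into the bromide under neutral conditions without allylic transposition, loss of geometry or silyl cleavage.

Step 5
Reactants: 8 methacrolein; 9 propargyl bromide
Product: 11 rac-2-methylhex-1-en-5-yn-3-ol, via allenylzinc bromide 10 (not isolated)
Conditions: Zn, THF, 0 °C → rt; H2O work-up
Reagents that add atoms: none
Why: Zinc-mediated Barbier propargylation, in which the allenylzinc adds to the aldehyde through an SE2′ transition state to give the homopropargylic alcohol; the racemic carbinol centre is oxidised away in step 14.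

Step 6
Reactants: 11 rac-2-methylhex-1-en-5-yn-3-ol
Product: 12 rac-1-methoxy-4-{[(2-methylhex-1-en-5-yn-3-yl)oxy]methyl}benzene
Conditions: NaH, THF–DMF, 0 °C; PMBCl, Bu4NI (cat.), rt
Reagents that add atoms: 4-methoxybenzyl chloride, COc1ccc(CCl)cc1
Why: Williamson etherification installs a PMB ether that survives Grignard, fluoride, titanium–peroxide and acylation conditions and is later removed oxidatively at neutral pH.

Step 7
Reactants: 12 rac-1-methoxy-4-{[(2-methylhex-1-en-5-yn-3-yl)oxy]methyl}benzene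
Product: 14 rac-5-[(4-methoxybenzyl)oxy]-6-methylhept-6-en-2-yn-1-ol, via lithium acetylide 13 (not isolated)
Conditions: n-BuLi, THF, −78 °C; (CH2O)n, −78 °C → rt
Reagents that add atoms: formaldehyde (from paraformaldehyde), C=O
Why: Acetylide hydroxymethylation (deprotonation of the terminal alkyne and addition to formaldehyde) adds C12 and creates the propargylic alcohol needed to direct the next step.

Step 8
Reactants: 14 rac-5-[(4-methoxybenzyl)oxy]-6-methylhept-6-en-2-yn-1-ol; 7 (2E)-1-bromo-3-{[(tert-butyldimethylsilyl)oxy]methyl}hepta-2,6-diene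
Product: 16 (2E,5E)-6-{[(tert-butyldimethylsilyl)oxy]methyl}-3-{2-[(4-methoxybenzyl)oxy]-3-methylbut-3-en-1-yl}-2-methyldeca-2,5,9-trien-1-ol, via cyclic vinylmagnesium alkoxide 15 (not isolated)
Conditions: MeMgBr (2.5 equiv), CuI (10 mol %), THF, −10 °C → rt; then 7, −20 °C → rt
Reagents that add atoms: methylmagnesium bromide, C[Mg]Br
Why: Alkoxide-directed, copper-catalysed anti-carbomagnesiation (Duboudin–Jousseaume type) puts methyl on the proximal carbon and magnesium on the distal carbon cis to CH2O, and copper-catalysed SN2 allylation with retention then places C6 cis to C12 in the tetrasubstituted alkene.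

Step 9
Reactants: 16 (2E,5E)-6-{[(tert-butyldimethylsilyl)oxy]methyl}-3-{2-[(4-methoxybenzyl)oxy]-3-methylbut-3-en-1-yl}-2-methyldeca-2,5,9-trien-1-ol
Product: 17 [(2S,3S)-3-[(2E)-3-{[(tert-butyldimethylsilyl)oxy]methyl}hepta-2,6-dien-1-yl]-3-{2-[(4-methoxybenzyl)oxy]-3-methylbut-3-en-1-yl}-2-methyloxiran-2-yl]methanol
Conditions: Ti(OiPr)4 (10 mol %), L-(+)-diethyl tartrate (12 mol %), t-BuOOH, 4 Å MS, CH2Cl2, −25 °C
Reagents that add atoms: tert-butyl hydroperoxide, CC(C)(C)OO
Why: Sharpless asymmetric epoxidation of the only free allylic alcohol; the L-(+)-tartrate catalyst delivers oxygen to the face that gives C7 and C11 both S (the same facial sense as geraniol to its 2S,3S-epoxide), and the other alkenes are inert.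

Step 10
Reactants: 17 [(2S,3S)-3-[(2E)-3-{[(tert-butyldimethylsilyl)oxy]methyl}hepta-2,6-dien-1-yl]-3-{2-[(4-methoxybenzyl)oxy]-3-methylbut-3-en-1-yl}-2-methyloxiran-2-yl]methanol
Product: 18 [(2S,3S)-3-[(2E)-3-(hydroxymethyl)hepta-2,6-dien-1-yl]-3-{2-[(4-methoxybenzyl)oxy]-3-methylbut-3-en-1-yl}-2-methyloxiran-2-yl]methanol
Conditions: Bu4NF, THF, 0 °C
Reagents that add atoms: none
Why: Fluoride desilylation unmasks the C15 allylic alcohol while the PMB ether and the fully substituted oxirane are untouched.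

Step 11
Reactants: 18 [(2S,3S)-3-[(2E)-3-(hydroxymethyl)hepta-2,6-dien-1-yl]-3-{2-[(4-methoxybenzyl)oxy]-3-methylbut-3-en-1-yl}-2-methyloxiran-2-yl]methanol
Product: 19 [(2S,3R)-3-{[(2R,3R)-3-(but-3-en-1-yl)-3-(hydroxymethyl)oxiran-2-yl]methyl}-3-{2-[(4-methoxybenzyl)oxy]-3-methylbut-3-en-1-yl}-2-methyloxiran-2-yl]methanol
Conditions: Ti(OiPr)4 (10 mol %), D-(−)-diethyl tartrate (12 mol %), t-BuOOH (1.2 equiv), 4 Å MS, CH2Cl2, −25 °C
Reagents that add atoms: tert-butyl hydroperoxide, CC(C)(C)OO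
Why: Second Sharpless asymmetric epoxidation on the only remaining allylic alcohol; the D-(−)-tartrate catalyst sets C4 and C5 both R under reagent control, and the alkene geometry from steps 2–3 makes the oxirane cis (C3 and C6 on the same side).

Step 12
Reactants: 19 [(2S,3R)-3-{[(2R,3R)-3-(but-3-en-1-yl)-3-(hydroxymethyl)oxiran-2-yl]methyl}-3-{2-[(4-methoxybenzyl)oxy]-3-methylbut-3-en-1-yl}-2-methyloxiran-2-yl]methanol
Product: 20 [(2S,3R)-3-{[(2R,3R)-3-(acetoxymethyl)-3-(but-3-en-1-yl)oxiran-2-yl]methyl}-3-{2-[(4-methoxybenzyl)oxy]-3-methylbut-3-en-1-yl}-2-methyloxiran-2-yl]methyl acetate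
Conditions: Ac2O, pyridine, DMAP (cat.), CH2Cl2, 0 °C
Reagents that add atoms: acetic anhydride, CC(=O)OC(C)=O
Why: Acylation of both primary alcohols installs the two acetates of the target and removes the hydroxyl nucleophiles next to the oxiranes.

Step 13
Reactants: 20 [(2S,3R)-3-{[(2R,3R)-3-(acetoxymethyl)-3-(but-3-en-1-yl)oxiran-2-yl]methyl}-3-{2-[(4-methoxybenzyl)oxy]-3-methylbut-3-en-1-yl}-2-methyloxiran-2-yl]methyl acetate
Product: 21 [(2S,3R)-3-{[(2R,3R)-3-(acetoxymethyl)-3-(but-3-en-1-yl)oxiran-2-yl]methyl}-3-(2-hydroxy-3-methylbut-3-en-1-yl)-2-methyloxiran-2-yl]methyl acetate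
Conditions: DDQ, CH2Cl2–pH 7 phosphate buffer, 0 °C → rt
Reagents that add atoms: none
Why: Oxidative PMB ether cleavage by DDQ at neutral pH frees the C9 carbinol without touching acetates, oxiranes or alkenes.

Step 14
Reactants: 21 [(2S,3R)-3-{[(2R,3R)-3-(acetoxymethyl)-3-(but-3-en-1-yl)oxiran-2-yl]methyl}-3-(2-hydroxy-3-methylbut-3-en-1-yl)-2-methyloxiran-2-yl]methyl acetate
Product: 22 [(2S,3S)-3-{[(2R,3R)-3-(acetoxymethyl)-3-(but-3-en-1-yl)oxiran-2-yl]methyl}-2-methyl-3-(3-methyl-2-oxobut-3-en-1-yl)oxiran-2-yl]methyl acetate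
Conditions: Dess–Martin periodinane, NaHCO3, CH2Cl2, 0 °C → rt
Reagents that add atoms: none
Why: Dess–Martin oxidation of the secondary allylic alcohol gives the isopropenyl ketone, merges the two C9 epimers into one compound, and is non-basic so the β,γ-epoxy ketone does not eliminate.

Step 15
Reactants: 22 [(2S,3S)-3-{[(2R,3R)-3-(acetoxymethyl)-3-(but-3-en-1-yl)oxiran-2-yl]methyl}-2-methyl-3-(3-methyl-2-oxobut-3-en-1-yl)oxiran-2-yl]methyl acetate
Product: 23 CNP0185847.4, (1(10)Z,4R,5R,7S,11S)-12,15-diacetoxy-4,5:7,11-diepoxygermacr-1(10)-en-9-one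
Conditions: second-generation Hoveyda–Grubbs catalyst (10 mol %), toluene (1 mM), 80 °C
Reagents that add atoms: none
Why: Ring-closing metathesis between the terminal alkene and the isopropenyl ketone closes the ten-membered ring with loss of ethylene; the ring-cis (Z) trisubstituted enone is expected because it is the less strained isomer in a cyclodecenone, and no stereocentre is touched.

## Compound list

1 | but-2-yne-1,4-diol | OCC#CCO | starting material
2 | 4-[(tert-butyldimethylsilyl)oxy]but-2-yn-1-ol | OCC#CCO[Si](C)(C)C(C)(C)C | intermediate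
3 | sodium 3-{[(tert-butyldimethylsilyl)oxy]methyl}-2,2-bis(2-methoxyethoxy)-2,5-dihydro-1,2-oxaaluminol-2-uide (cyclic vinylalanate) | [Na+].COCCO[Al-]1(OCCOC)OCC=C1CO[Si](C)(C)C(C)(C)C | intermediate (not isolated)
4 | (2Z)-4-[(tert-butyldimethylsilyl)oxy]-3-iodobut-2-en-1-ol | OC/C=C(/CO[Si](C)(C)C(C)(C)C)I | intermediate
5 | but-3-en-1-ylzinc bromide | C=CCC[Zn]Br | starting material
6 | (2E)-3-{[(tert-butyldimethylsilyl)oxy]methyl}hepta-2,6-dien-1-ol | OC/C=C(/CO[Si](C)(C)C(C)(C)C)CCC=C | intermediate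
7 | (2E)-1-bromo-3-{[(tert-butyldimethylsilyl)oxy]methyl}hepta-2,6-diene | BrC/C=C(/CO[Si](C)(C)C(C)(C)C)CCC=C | intermediate
8 | methacrolein (2-methylprop-2-enal) | CC(=C)C=O | starting material
9 | propargyl bromide (3-bromoprop-1-yne) | C#CCBr | starting material
10 | allenylzinc bromide (propa-1,2-dien-1-ylzinc bromide) | C=C=C[Zn]Br | intermediate (not isolated)
11 | rac-2-methylhex-1-en-5-yn-3-ol | C#CCC(O)C(C)=C | intermediate
12 | rac-1-methoxy-4-{[(2-methylhex-1-en-5-yn-3-yl)oxy]methyl}benzene | C#CCC(OCc1ccc(OC)cc1)C(C)=C | intermediate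
13 | lithium acetylide of 12 | [Li]C#CCC(OCc1ccc(OC)cc1)C(C)=C | intermediate (not isolated)
14 | rac-5-[(4-methoxybenzyl)oxy]-6-methylhept-6-en-2-yn-1-ol | OCC#CCC(OCc1ccc(OC)cc1)C(C)=C | intermediate
15 | 3-{2-[(4-methoxybenzyl)oxy]-3-methylbut-3-en-1-yl}-4-methyl-2,5-dihydro-1,2-oxamagnesole (cyclic vinylmagnesium alkoxide) | CC1=C(CC(OCc2ccc(OC)cc2)C(C)=C)[Mg]OC1 | intermediate (not isolated)
16 | (2E,5E)-6-{[(tert-butyldimethylsilyl)oxy]methyl}-3-{2-[(4-methoxybenzyl)oxy]-3-methylbut-3-en-1-yl}-2-methyldeca-2,5,9-trien-1-ol (racemic at the PMB-oxy carbon) | OC/C(C)=C(/CC(OCc1ccc(OC)cc1)C(C)=C)C/C=C(/CO[Si](C)(C)C(C)(C)C)CCC=C | intermediate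
17 | [(2S,3S)-3-[(2E)-3-{[(tert-butyldimethylsilyl)oxy]methyl}hepta-2,6-dien-1-yl]-3-{2-[(4-methoxybenzyl)oxy]-3-methylbut-3-en-1-yl}-2-methyloxiran-2-yl]methanol (C9 epimers) | OC[C@]1(C)O[C@]1(CC(OCc2ccc(OC)cc2)C(C)=C)C/C=C(/CO[Si](C)(C)C(C)(C)C)CCC=C | intermediate
18 | [(2S,3S)-3-[(2E)-3-(hydroxymethyl)hepta-2,6-dien-1-yl]-3-{2-[(4-methoxybenzyl)oxy]-3-methylbut-3-en-1-yl}-2-methyloxiran-2-yl]methanol (C9 epimers) | OC[C@]1(C)O[C@]1(CC(OCc2ccc(OC)cc2)C(C)=C)C/C=C(/CO)CCC=C | intermediate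
19 | [(2S,3R)-3-{[(2R,3R)-3-(but-3-en-1-yl)-3-(hydroxymethyl)oxiran-2-yl]methyl}-3-{2-[(4-methoxybenzyl)oxy]-3-methylbut-3-en-1-yl}-2-methyloxiran-2-yl]methanol (C9 epimers) | OC[C@]1(C)O[C@]1(CC(OCc2ccc(OC)cc2)C(C)=C)C[C@H]3O[C@@]3(CO)CCC=C | intermediate
20 | [(2S,3R)-3-{[(2R,3R)-3-(acetoxymethyl)-3-(but-3-en-1-yl)oxiran-2-yl]methyl}-3-{2-[(4-methoxybenzyl)oxy]-3-methylbut-3-en-1-yl}-2-methyloxiran-2-yl]methyl acetate (C9 epimers) | CC(=O)OC[C@]1(C)O[C@]1(CC(OCc2ccc(OC)cc2)C(C)=C)C[C@H]3O[C@@]3(COC(C)=O)CCC=C | intermediate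
21 | [(2S,3R)-3-{[(2R,3R)-3-(acetoxymethyl)-3-(but-3-en-1-yl)oxiran-2-yl]methyl}-3-(2-hydroxy-3-methylbut-3-en-1-yl)-2-methyloxiran-2-yl]methyl acetate (C9 epimers) | CC(=O)OC[C@]1(C)O[C@]1(CC(O)C(C)=C)C[C@H]2O[C@@]2(COC(C)=O)CCC=C | intermediate
22 | [(2S,3S)-3-{[(2R,3R)-3-(acetoxymethyl)-3-(but-3-en-1-yl)oxiran-2-yl]methyl}-2-methyl-3-(3-methyl-2-oxobut-3-en-1-yl)oxiran-2-yl]methyl acetate | CC(=O)OC[C@]1(C)O[C@]1(CC(=O)C(C)=C)C[C@H]2O[C@@]2(COC(C)=O)CCC=C | intermediate
23 | CNP0185847.4, (1(10)Z,4R,5R,7S,11S)-12,15-diacetoxy-4,5:7,11-diepoxygermacr-1(10)-en-9-one | CC(=O)OC[C@]12CC/C=C(/C)C(=O)C[C@]3(C[C@H]1O2)O[C@@]3(C)COC(C)=O | target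

## Step count and risks

Total step count: 15. Longest linear sequence: 12 steps (steps 1–4, then 8–15, from 1); the fragment B branch is steps 5–7.

Steps most likely to fail:

Step 8 (one-pot methylmagnesiation and allylation). Carbomagnesiation of an internal alkynol with MeMgBr can be slow, and residual MeMgBr competes for bromide 7 or gives SN2′ product. Fallback: set out from 14, run the same copper-catalysed methylmagnesiation but quench the vinylmagnesium 15 with Bu3SnCl to isolate (2Z)-5-[(4-methoxybenzyl)oxy]-2,6-dimethyl-3-(tributylstannyl)hepta-2,6-dien-1-ol F1, whose geometry can be checked by NOE. A Stille allyl–vinyl coupling of F1 with 7 (Pd2(dba)3, AsPh3, CuI, DMF, 40 °C) then comes back to the route at 16. This replaces the Grignard displacement by a palladium cross-coupling and uses 7 stoichiometrically.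

Step 11 (second epoxidation with a free epoxy alcohol present). The C12 hydroxyl of 18/19 can open the new C4–C5 oxirane at C5 under titanium catalysis (six-membered ether formation). Fallback: set out from 17 and cap the C12 hydroxyl first (Ac2O, pyridine) to give [(2S,3S)-3-[(2E)-3-{[(tert-butyldimethylsilyl)oxy]methyl}hepta-2,6-dien-1-yl]-3-{2-[(4-methoxybenzyl)oxy]-3-methylbut-3-en-1-yl}-2-methyloxiran-2-yl]methyl acetate F2. Desilylation (Bu4NF buffered with AcOH) gives [(2S,3S)-3-[(2E)-3-(hydroxymethyl)hepta-2,6-dien-1-yl]-3-{2-[(4-methoxybenzyl)oxy]-3-methylbut-3-en-1-yl}-2-methyloxiran-2-yl]methyl acetate F3. Epoxidation with the D-(−)-tartrate system gives [(2S,3R)-3-{[(2R,3R)-3-(but-3-en-1-yl)-3-(hydroxymethyl)oxiran-2-yl]methyl}-3-{2-[(4-methoxybenzyl)oxy]-3-methylbut-3-en-1-yl}-2-methyloxiran-2-yl]methyl acetate F4, and a second acetylation comes back to the route at 20. This costs two extra steps but removes the internal nucleophile before the second oxirane exists.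

Step 15 (ring-closing metathesis to a ten-membered trisubstituted enone). Oligomerisation, slow closure onto the electron-poor 1,1-disubstituted olefin, or the ring-trans isomer are all possible. Fallback: set out from 21 and close the ring one step earlier on the sp3 carbinol, where the 1,1-disubstituted olefin is electron-rich and hydroxyl-activated (second-generation Grubbs catalyst, CH2Cl2, 1 mM, reflux). This gives (1(10)Z,4R,5R,7R,11S)-12,15-diacetoxy-4,5:7,11-diepoxygermacr-1(10)-en-9-ol F5 as C9 epimers, and Dess–Martin oxidation of F5 comes back to the route at 23. The order of oxidation and cyclisation is reversed, so the ring is formed without the conjugated enone in place.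

## Further compounds

F1 | step 8 | (2Z)-5-[(4-methoxybenzyl)oxy]-2,6-dimethyl-3-(tributylstannyl)hepta-2,6-dien-1-ol | OC/C(C)=C(/CC(OCc1ccc(OC)cc1)C(C)=C)[Sn](CCCC)(CCCC)CCCC
F2 | step 11 | [(2S,3S)-3-[(2E)-3-{[(tert-butyldimethylsilyl)oxy]methyl}hepta-2,6-dien-1-yl]-3-{2-[(4-methoxybenzyl)oxy]-3-methylbut-3-en-1-yl}-2-methyloxiran-2-yl]methyl acetate | CC(=O)OC[C@]1(C)O[C@]1(CC(OCc2ccc(OC)cc2)C(C)=C)C/C=C(/CO[Si](C)(C)C(C)(C)C)CCC=C
F3 | step 11 | [(2S,3S)-3-[(2E)-3-(hydroxymethyl)hepta-2,6-dien-1-yl]-3-{2-[(4-methoxybenzyl)oxy]-3-methylbut-3-en-1-yl}-2-methyloxiran-2-yl]methyl acetate | CC(=O)OC[C@]1(C)O[C@]1(CC(OCc2ccc(OC)cc2)C(C)=C)C/C=C(/CO)CCC=C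
F4 | step 11 | [(2S,3R)-3-{[(2R,3R)-3-(but-3-en-1-yl)-3-(hydroxymethyl)oxiran-2-yl]methyl}-3-{2-[(4-methoxybenzyl)oxy]-3-methylbut-3-en-1-yl}-2-methyloxiran-2-yl]methyl acetate | CC(=O)OC[C@]1(C)O[C@]1(CC(OCc2ccc(OC)cc2)C(C)=C)C[C@H]3O[C@@]3(CO)CCC=C
F5 | step 15 | (1(10)Z,4R,5R,7R,11S)-12,15-diacetoxy-4,5:7,11-diepoxygermacr-1(10)-en-9-ol (C9 epimers) | CC(=O)OC[C@]12CC/C=C(/C)C(O)C[C@]3(C[C@H]1O2)O[C@@]3(C)COC(C)=O
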